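**Plan**

1. Retrosynthetic cuts, in order: the two O‑benzyl bonds; the C2'–phenyl bond of ring F; O1'–C2' and C2'–C3' of the chromone; C4–C6' and C4–C4a (two Friedel–Crafts bonds from one aldehyde carbon); the O1–C2 aryl ether.
2. Numbering: flavan unit O1, C2–C8a with arene ring A and pyran ring C; flavanone unit primed, with arene ring D and pyranone ring F.
3. Enabling feature: C2' holds its phenyl β to the C4' carbonyl of ring F and is the only centre that can epimerise (retro‑oxa‑Michael), so ring F is carried as a flat 4H‑chromen‑4‑one (C2'=C3') and C2' is made in the last C–C bond formation.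
4. Forward order: ring A phenol; aryl ether O1–C2; aldehyde; ring C closes and ring D is attached at C4 in one acid operation; O5' is benzylated, O1' is freed and ring F is closed as the chromone; phenyl is added to C2'; both benzyl ethers are removed.
5. Stereochemistry: C2 (S) from (R)‑1‑phenylbut‑3‑en‑1‑ol by Mitsunobu inversion; C4 (S, 2,4‑trans) by substrate control in the capture of the flavan‑4‑yl cation; C2' (R) by the chiral pyridine‑oxazoline ligand on divalent palladium.
6. Ring D enters as the mono‑allyl ether of 2',6'‑dihydroxy‑4'‑methoxyacetophenone, so that the oxygen next to the flavanyl group becomes the O5' benzyl ether and only the other oxygen can close ring F.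

Key step: step 13

Remark: the (S)‑configured pyridine‑oxazoline ligand is assumed to show on the chromone the facial preference it shows on cyclic enones, which corresponds to 2'R.

**Route**

Step 1
Reactants: 1 4‑methoxyphenol
Product: 2 2,6‑dibromo‑4‑methoxyphenol
Conditions: Br2 (2.1 equiv), CH2Cl2, 0 °C → rt
Reagents that add atoms: bromine, BrBr
Why: Electrophilic aromatic bromination in which the hydroxyl outranks the methoxy group as director, so both bromines should enter ortho to OH (the para position is blocked) and mark the two carbons that will carry O1 and O7 of ring A.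

Step 2
Reactants: 2 2,6‑dibromo‑4‑methoxyphenol
Product: 3 1,3‑dibromo‑2,5‑dimethoxybenzene
Conditions: MeI, K2CO3, acetone, reflux
Reagents that add atoms: iodomethane, CI
Why: Williamson methylation of an acidic, doubly ortho‑brominated phenoxide, which fixes the future C8 methoxy group.

Step 3
Reactants: 3 1,3‑dibromo‑2,5‑dimethoxybenzene
Product: 6 3‑bromo‑2,5‑dimethoxyphenol, via aryllithium 4 (not isolated), via dimethyl arylboronate 5 (not isolated)
Conditions: n‑BuLi (1.0 equiv), THF, −78 °C; B(OMe)3, −78 °C → rt; then AcOH, 30% H2O2, 0 °C → rt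
Reagents that add atoms: hydrogen peroxide, OO
Why: Bromine–lithium exchange should stop after one bromine because the aryllithium does not exchange again, and borate trapping followed by peroxide oxidation (aryl shift from boron to oxygen) turns that C–Br into C–OH.

Step 4
Reactants: 6 3‑bromo‑2,5‑dimethoxyphenol
Product: 7 1‑(benzyloxy)‑3‑bromo‑2,5‑dimethoxybenzene
Conditions: BnBr, K2CO3, DMF, rt
Reagents that add atoms: benzyl bromide, BrCc1ccccc1
Why: Williamson benzylation, which installs the hydrogenolysable protecting group on the future O7.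

Step 5
Reactants: 7 1‑(benzyloxy)‑3‑bromo‑2,5‑dimethoxybenzene
Product: 10 3‑(benzyloxy)‑2,5‑dimethoxyphenol, via aryllithium 8 (not isolated), via dimethyl arylboronate 9 (not isolated)
Conditions: n‑BuLi (1.05 equiv), THF, −78 °C; B(OMe)3, −78 °C → rt; then AcOH, 30% H2O2, 0 °C → rt
Reagents that add atoms: hydrogen peroxide, OO
Why: The same bromine–lithium exchange, borylation and oxidation sequence, in which exchange at −78 °C should be faster than deprotonation of the benzyl ether, delivers the ring A phenol with its four oxygens in place.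

Step 6
Reactants: 10 3‑(benzyloxy)‑2,5‑dimethoxyphenol; 11 (R)‑1‑phenylbut‑3‑en‑1‑ol
Product: 12 (S)‑1‑(benzyloxy)‑2,5‑dimethoxy‑3‑[(1‑phenylbut‑3‑en‑1‑yl)oxy]benzene
Conditions: PPh3, DIAD, toluene, 0 °C → rt
Reagents that add atoms: none
Why: Mitsunobu etherification, in which the phenoxide displaces the alkoxyphosphonium group by SN2 with inversion (R → S) and so sets the future C2, the non‑polar solvent and low temperature being chosen to suppress ionisation of the benzylic centre.

Step 7
Reactants: 12 (S)‑1‑(benzyloxy)‑2,5‑dimethoxy‑3‑[(1‑phenylbut‑3‑en‑1‑yl)oxy]benzene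
Product: 14 (S)‑3‑[3‑(benzyloxy)‑2,5‑dimethoxyphenoxy]‑3‑phenylpropanal, via 1,2‑diol 13 (not isolated)
Conditions: OsO4 (2 mol %), NaIO4 (4 equiv), 2,6‑lutidine, dioxane–H2O (3:1), rt; aldehyde used at once
Reagents that add atoms: osmium tetroxide, O=[Os](=O)(=O)=O; sodium periodate, [Na+].[O-]I(=O)(=O)=O (terminal oxygen source)
Why: Lemieux–Johnson oxidation, in which dihydroxylation of the only alkene and periodate cleavage of the diol remove one carbon under buffered conditions that should spare the electron‑rich arene, the benzyl ether and the C–O stereocentre.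

Step 8
Reactants: 15 2',6'‑dihydroxy‑4'‑methoxyacetophenone
Product: 16 2'‑(allyloxy)‑6'‑hydroxy‑4'‑methoxyacetophenone
Conditions: allyl bromide (1.05 equiv), K2CO3, acetone, reflux
Reagents that add atoms: allyl bromide, C=CCBr
Why: Williamson mono‑allylation of a symmetric diol, which should stop after one alkylation because the remaining hydroxyl is locked in a hydrogen bond to the carbonyl.

Step 9
Reactants: 14 (S)‑3‑[3‑(benzyloxy)‑2,5‑dimethoxyphenoxy]‑3‑phenylpropanal; 16 2'‑(allyloxy)‑6'‑hydroxy‑4'‑methoxyacetophenone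
Product: 18 1‑{6‑(allyloxy)‑3‑[(2S,4S)‑7‑(benzyloxy)‑5,8‑dimethoxyflavan‑4‑yl]‑2‑hydroxy‑4‑methoxyphenyl}ethanone (2,4‑trans flavan), via flavan‑4‑ol 17 (not isolated)
Conditions: BF3·OEt2 (0.2 equiv), 16 (1.5 equiv), CH2Cl2, −40 → 0 °C
Reagents that add atoms: none
Why: Friedel–Crafts hydroxyalkylation then alkylation, in which the activated aldehyde is attacked by the ring A carbon ortho to the ether oxygen (six‑membered closure of ring C), the flavan‑4‑ol ionises to a cation stabilised by O1, the C5 methoxy and the C7 benzyloxy groups, and 16 captures it at the less hindered carbon ortho to its chelated hydroxyl along a pseudo‑axial path anti to the equatorial C2 phenyl, which should give the 2,4‑trans isomer.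

Step 10
Reactants: 18 1‑{6‑(allyloxy)‑3‑[(2S,4S)‑7‑(benzyloxy)‑5,8‑dimethoxyflavan‑4‑yl]‑2‑hydroxy‑4‑methoxyphenyl}ethanone
Product: 19 1‑{6‑(allyloxy)‑2‑(benzyloxy)‑3‑[(2S,4S)‑7‑(benzyloxy)‑5,8‑dimethoxyflavan‑4‑yl]‑4‑methoxyphenyl}ethanone
Conditions: BnBr, K2CO3, n‑Bu4NI (cat.), DMF, 60 °C
Reagents that add atoms: benzyl bromide, BrCc1ccccc1
Why: Williamson benzylation of the only free phenol, which is chelated and hindered and therefore needs warm DMF and iodide catalysis, fixes the oxygen next to the flavanyl group as the future O5' ether.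

Step 11
Reactants: 19 1‑{6‑(allyloxy)‑2‑(benzyloxy)‑3‑[(2S,4S)‑7‑(benzyloxy)‑5,8‑dimethoxyflavan‑4‑yl]‑4‑methoxyphenyl}ethanone
Product: 20 1‑{2‑(benzyloxy)‑3‑[(2S,4S)‑7‑(benzyloxy)‑5,8‑dimethoxyflavan‑4‑yl]‑6‑hydroxy‑4‑methoxyphenyl}ethanone
Conditions: Pd(PPh3)4 (5 mol %), morpholine, THF, rt
Reagents that add atoms: none
Why: Tsuji–Trost deallylation, in which zerovalent palladium ionises the allyl aryl ether to a π‑allyl complex that morpholine intercepts, frees the future O1' while benzyl and methyl ethers stay untouched.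

Step 12
Reactants: 20 1‑{2‑(benzyloxy)‑3‑[(2S,4S)‑7‑(benzyloxy)‑5,8‑dimethoxyflavan‑4‑yl]‑6‑hydroxy‑4‑methoxyphenyl}ethanone
Product: 22 5‑(benzyloxy)‑6‑[(2S,4S)‑7‑(benzyloxy)‑5,8‑dimethoxyflavan‑4‑yl]‑7‑methoxy‑4H‑chromen‑4‑one, via enaminone 21 (not isolated)
Conditions: Me2NCH(OMe)2, toluene, 100 °C; evaporate; then 2 M aq. HCl, CH2Cl2, rt
Reagents that add atoms: N,N‑dimethylformamide dimethyl acetal, COC(OC)N(C)C
Why: Enaminone formation at the acetyl methyl group followed by acid‑promoted 6‑endo addition of the single free phenol and loss of dimethylamine is the standard chromone synthesis, and with O5' benzylated only closure through O1' is possible.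

Step 13
Reactants: 22 5‑(benzyloxy)‑6‑[(2S,4S)‑7‑(benzyloxy)‑5,8‑dimethoxyflavan‑4‑yl]‑7‑methoxy‑4H‑chromen‑4‑one; 23 phenylboronic acid
Product: 24 (2R)‑5‑(benzyloxy)‑6‑[(2S,4S)‑7‑(benzyloxy)‑5,8‑dimethoxyflavan‑4‑yl]‑7‑methoxyflavanone
Conditions: Pd(OCOCF3)2 (10 mol %), (S)‑4‑tert‑butyl‑2‑(pyridin‑2‑yl)‑4,5‑dihydrooxazole (12 mol %), NH4PF6 (30 mol %), H2O (5 equiv), 23 (3 equiv), ClCH2CH2Cl, 60 °C
Reagents that add atoms: none
Why: Transmetallation of 23 to the cationic, ligand‑bound divalent palladium centre gives a phenylpalladium species that binds the C2'=C3' bond of ring F, migratory insertion puts phenyl on C2' and palladium on C3', and protonolysis of the palladium enolate by water releases the flavanone without a change of oxidation state. The closest known reaction type is the palladium/pyridine‑oxazoline conjugate addition of arylboronic acids to chromones, which gives flavanones directly. No ring is closed: ring F is already present as the pyranone and is only saturated at C2'–C3'. The new C2' centre (R) is set by the catalyst, the tert‑butyl group of the (S)‑ligand deciding which face of the flat pyranone receives phenyl, while C2 and C4 sit on the C6' substituent at the far edge of ring D and should have little influence. The step needs 1,4‑ over 1,2‑addition, a clean face choice and no opening of ring F; conjugation of C2'=C3' with the C4' carbonyl secures the first, and the O5' benzyl ether (no peri‑hydroxyl chelation, no phenoxide) together with the near‑neutral medium secures the others. Any 2'S product is a diastereomer of 24 and should be removable by chromatography.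

Step 14
Reactants: 24 (2R)‑5‑(benzyloxy)‑6‑[(2S,4S)‑7‑(benzyloxy)‑5,8‑dimethoxyflavan‑4‑yl]‑7‑methoxyflavanone
Product: 25 (2R)‑5‑hydroxy‑6‑[(2S,4S)‑7‑hydroxy‑5,8‑dimethoxyflavan‑4‑yl]‑7‑methoxyflavanone (CNP0301559.1)
Conditions: H2 (1 atm), 10% Pd/C, EtOAc, rt
Reagents that add atoms: none
Why: Hydrogenolysis of the two aryl benzyl ethers under neutral conditions should leave the base‑labile C2' centre, the ketone and the cyclic benzylic C–O bonds of rings C and F intact.

**Compound list**

1 | 4‑methoxyphenol | COc1ccc(O)cc1 | starting material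
2 | 2,6‑dibromo‑4‑methoxyphenol | COc1cc(Br)c(O)c(Br)c1 | intermediate
3 | 1,3‑dibromo‑2,5‑dimethoxybenzene | COc1cc(Br)c(OC)c(Br)c1 | intermediate
4 | (3‑bromo‑2,5‑dimethoxyphenyl)lithium (not isolated) | [Li]c1cc(OC)cc(Br)c1OC | intermediate
5 | dimethyl (3‑bromo‑2,5‑dimethoxyphenyl)boronate (not isolated) | COB(OC)c1cc(OC)cc(Br)c1OC | intermediate
6 | 3‑bromo‑2,5‑dimethoxyphenol | Oc1cc(OC)cc(Br)c1OC | intermediate
7 | 1‑(benzyloxy)‑3‑bromo‑2,5‑dimethoxybenzene | COc1cc(Br)c(OC)c(OCc2ccccc2)c1 | intermediate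
8 | [3‑(benzyloxy)‑2,5‑dimethoxyphenyl]lithium (not isolated) | [Li]c1cc(OC)cc(OCc2ccccc2)c1OC | intermediate
9 | dimethyl [3‑(benzyloxy)‑2,5‑dimethoxyphenyl]boronate (not isolated) | COB(OC)c1cc(OC)cc(OCc2ccccc2)c1OC | intermediate
10 | 3‑(benzyloxy)‑2,5‑dimethoxyphenol | Oc1cc(OC)cc(OCc2ccccc2)c1OC | intermediate
11 | (R)‑1‑phenylbut‑3‑en‑1‑ol | C=CC[C@@H](O)c1ccccc1 | starting material
12 | (S)‑1‑(benzyloxy)‑2,5‑dimethoxy‑3‑[(1‑phenylbut‑3‑en‑1‑yl)oxy]benzene | C=CC[C@H](Oc1cc(OC)cc(OCc2ccccc2)c1OC)c1ccccc1 | intermediate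
13 | (4S)‑4‑[3‑(benzyloxy)‑2,5‑dimethoxyphenoxy]‑4‑phenylbutane‑1,2‑diol, both C2 epimers (not isolated) | OCC(O)C[C@H](Oc1cc(OC)cc(OCc2ccccc2)c1OC)c1ccccc1 | intermediate
14 | (S)‑3‑[3‑(benzyloxy)‑2,5‑dimethoxyphenoxy]‑3‑phenylpropanal | O=CC[C@H](Oc1cc(OC)cc(OCc2ccccc2)c1OC)c1ccccc1 | intermediate
15 | 2',6'‑dihydroxy‑4'‑methoxyacetophenone | CC(=O)c1c(O)cc(OC)cc1O | starting material
16 | 2'‑(allyloxy)‑6'‑hydroxy‑4'‑methoxyacetophenone | CC(=O)c1c(O)cc(OC)cc1OCC=C | intermediate
17 | (2S)‑7‑(benzyloxy)‑5,8‑dimethoxyflavan‑4‑ol, both C4 epimers (not isolated) | OC1C[C@@H](c2ccccc2)Oc2c(OC)c(OCc3ccccc3)cc(OC)c21 | intermediate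
18 | 1‑{6‑(allyloxy)‑3‑[(2S,4S)‑7‑(benzyloxy)‑5,8‑dimethoxyflavan‑4‑yl]‑2‑hydroxy‑4‑methoxyphenyl}ethanone | COc1cc(OCC=C)c(C(C)=O)c(O)c1[C@@H]1C[C@@H](c2ccccc2)Oc2c(OC)c(OCc3ccccc3)cc(OC)c21 | intermediate
19 | 1‑{6‑(allyloxy)‑2‑(benzyloxy)‑3‑[(2S,4S)‑7‑(benzyloxy)‑5,8‑dimethoxyflavan‑4‑yl]‑4‑methoxyphenyl}ethanone | COc1cc(OCC=C)c(C(C)=O)c(OCc2ccccc2)c1[C@@H]1C[C@@H](c2ccccc2)Oc2c(OC)c(OCc3ccccc3)cc(OC)c21 | intermediate
20 | 1‑{2‑(benzyloxy)‑3‑[(2S,4S)‑7‑(benzyloxy)‑5,8‑dimethoxyflavan‑4‑yl]‑6‑hydroxy‑4‑methoxyphenyl}ethanone | COc1cc(O)c(C(C)=O)c(OCc2ccccc2)c1[C@@H]1C[C@@H](c2ccccc2)Oc2c(OC)c(OCc3ccccc3)cc(OC)c21 | intermediate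
21 | (E)‑1‑{2‑(benzyloxy)‑3‑[(2S,4S)‑7‑(benzyloxy)‑5,8‑dimethoxyflavan‑4‑yl]‑6‑hydroxy‑4‑methoxyphenyl}‑3‑(dimethylamino)prop‑2‑en‑1‑one (not isolated) | COc1cc(O)c(C(=O)/C=C/N(C)C)c(OCc2ccccc2)c1[C@@H]1C[C@@H](c2ccccc2)Oc2c(OC)c(OCc3ccccc3)cc(OC)c21 | intermediate
22 | 5‑(benzyloxy)‑6‑[(2S,4S)‑7‑(benzyloxy)‑5,8‑dimethoxyflavan‑4‑yl]‑7‑methoxy‑4H‑chromen‑4‑one | COc1cc2c(c(OCc3ccccc3)c1[C@@H]1C[C@@H](c3ccccc3)Oc3c(OC)c(OCc4ccccc4)cc(OC)c31)C(=O)C=CO2 | intermediate
23 | phenylboronic acid | OB(O)c1ccccc1 | starting material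
24 | (2R)‑5‑(benzyloxy)‑6‑[(2S,4S)‑7‑(benzyloxy)‑5,8‑dimethoxyflavan‑4‑yl]‑7‑methoxyflavanone | COc1cc2c(c(OCc3ccccc3)c1[C@@H]1C[C@@H](c3ccccc3)Oc3c(OC)c(OCc4ccccc4)cc(OC)c31)C(=O)C[C@H](c1ccccc1)O2 | intermediate
25 | (2R)‑5‑hydroxy‑6‑[(2S,4S)‑7‑hydroxy‑5,8‑dimethoxyflavan‑4‑yl]‑7‑methoxyflavanone (CNP0301559.1) | COc1cc2c(c(O)c1[C@@H]1C[C@@H](c3ccccc3)Oc3c(OC)c(O)cc(OC)c31)C(=O)C[C@H](c1ccccc1)O2 | target

**Step count and risks**

Total: 14 steps. Longest linear sequence: 13 steps (steps 1–7 and 9–14); step 8 is a one‑step side branch.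

Steps most likely to fail:

1. Step 13. The electron‑rich pyranone, with a benzyl ether peri to the carbonyl and a bulky C6' group, may insert slowly, so that protodeboronation outruns addition or the face choice erodes. The fallback sets out from 20. Claisen–Schmidt condensation with benzaldehyde (KOH, EtOH, rt) should give the (E)‑2'‑hydroxychalcone F1. NaOAc in refluxing EtOH then closes ring F by oxa‑Michael addition to a mixture of 24 and its C2' epimer F2. These are diastereomers because C2 and C4 are fixed, so chromatography should separate them. F2 is resubmitted to the same base, which reopens it to F1 and feeds 24. The route is rejoined at 24.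

2. Step 9. Before ring C closes, the enolisable β‑aryloxy aldehyde may lose the phenoxide by elimination, which would erase C2, or the cation may be captured with poor trans or site selectivity. The fallback sets out from 14. Pinnick oxidation (NaClO2, NaH2PO4, 2‑methylbut‑2‑ene, t‑BuOH–H2O) gives the carboxylic acid F3, which no longer eliminates readily. (CF3CO)2O in CH2Cl2 at 0 °C closes ring C by intramolecular Friedel–Crafts acylation to the flavanone F4. NaBH4 in MeOH gives flavan‑4‑ol 17, this time isolated. Catalytic BF3·OEt2 with 16 in CH2Cl2 then performs only the intermolecular arylation, and the route is rejoined at 18.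

3. Step 6. The benzylic alkoxyphosphonium ion may ionise or eliminate, which would erode the enantiopurity at C2 or give the diene. The fallback sets out from bromide 7 and forms the O1–C2 bond on the aryl side instead. Ullmann‑type etherification of 7 with commercial (S)‑1‑phenylbut‑3‑en‑1‑ol (SMILES C=CC[C@H](O)c1ccccc1) uses CuI, 3,4,7,8‑tetramethyl‑1,10‑phenanthroline and Cs2CO3 in toluene at 110 °C. It leaves the carbinol C–O bond untouched, so the configuration is retained and 12 is reached directly, bypassing steps 5 and 6. No compound outside the list is made (F0).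

**Further compounds**

F1 | step 13 | (E)‑1‑{2‑(benzyloxy)‑3‑[(2S,4S)‑7‑(benzyloxy)‑5,8‑dimethoxyflavan‑4‑yl]‑6‑hydroxy‑4‑methoxyphenyl}‑3‑phenylprop‑2‑en‑1‑one | COc1cc(O)c(C(=O)/C=C/c2ccccc2)c(OCc2ccccc2)c1[C@@H]1C[C@@H](c2ccccc2)Oc2c(OC)c(OCc3ccccc3)cc(OC)c21
F2 | step 13 | (2S)‑5‑(benzyloxy)‑6‑[(2S,4S)‑7‑(benzyloxy)‑5,8‑dimethoxyflavan‑4‑yl]‑7‑methoxyflavanone (C2' epimer of 24) | COc1cc2c(c(OCc3ccccc3)c1[C@@H]1C[C@@H](c3ccccc3)Oc3c(OC)c(OCc4ccccc4)cc(OC)c31)C(=O)C[C@@H](c1ccccc1)O2
F3 | step 9 | (S)‑3‑[3‑(benzyloxy)‑2,5‑dimethoxyphenoxy]‑3‑phenylpropanoic acid | OC(=O)C[C@H](Oc1cc(OC)cc(OCc2ccccc2)c1OC)c1ccccc1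
F4 | step 9 | (S)‑7‑(benzyloxy)‑5,8‑dimethoxyflavanone | O=C1C[C@@H](c2ccccc2)Oc2c(OC)c(OCc3ccccc3)cc(OC)c21
F0 | step 6 | none | none
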